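**Retrosynthetic overview**
1. Target 34 ⇐ nona-O-benzyl ether 33 by hydrogenolysis; the second dihydrofuran (C7″/C8″) ⇐ late Rh2(PTAD)4 carbene C–H insertion on the hydrazone of diaryl ketone 29, then acid cis→trans equilibration.
2. Seven-membered ring ⇐ acid-induced Friedel–Crafts closure of ring B onto the C7′ cation of (E)-stilbene 24, done before the second 3,5-dioxyphenyl ring is in place so that only one arene can close.
3. Stilbene 24 ⇐ Horner–Wadsworth–Emmons reaction of aldehyde 23 with phosphonate 7; the aldehyde comes from a laccase–TEMPO aerobic oxidation of alcohol 22.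
4. First dihydrofuran (C7/C8, the first stereocentres) ⇐ enantioselective Rh2(PTAD)4 1,5-C–H insertion of the diazo compound from ketone 17, then acid cis→trans equilibration.
5. Ketone 17 ⇐ symmetric dibromide 11 (from 3,5-dihydroxybenzyl alcohol) by mono Br/Li exchange and Weinreb acylation. Ring order: first dihydrofuran → seven-membered ring → second dihydrofuran.

**Conventions.** C7 (O-bearing) and C8 are the sp3 carbons of the first dihydrofuran; C7′ [CH(aryl)] and C8′ (CH2) belong to the seven-membered ring; C7″ (O-bearing) and C8″ belong to the second dihydrofuran. Ring A = 4-oxyphenyl on C7; ring B = 3,5-dioxyphenyl on C8 (its ortho carbon is bonded to C7′); ring C = 2,4-dioxyphenyl on C7′; ring D = central ring; ring E = 2,4-dioxyphenyl on C7″; the 3,5-dioxyphenyl group on C8″ is named in words. Rh2(PTAD)4 = dirhodium tetrakis[(1-adamantyl)(phthalimido)acetate].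

**Assumption.** The sense of induction of Rh2(PTAD)4 on the substrates of steps 12 and 22 is to be established on the first run, and the substrate-controlled closure of step 17 is taken to give the 7′R epimer.

**Route**

Step 1
Reactants: 1 3,5-bis(benzyloxy)benzoic acid
Product: 3 3,5-bis(benzyloxy)-N-methoxy-N-methylbenzamide, via acid chloride 2 (not isolated)
Conditions: (COCl)2, DMF (cat.), CH2Cl2, 0 °C → rt; then MeNHOMe·HCl, Et3N, 0 °C → rt
Reagents that add atoms: N,O-dimethylhydroxylamine hydrochloride, CNOC.Cl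
Why: Acid chloride formation and amidation (nucleophilic acyl substitution) give the Weinreb amide that later acylates aryllithiums once only.

Step 2
Reactants: 4 2,4-bis(benzyloxy)benzaldehyde
Product: 5 [2,4-bis(benzyloxy)phenyl]methanol
Conditions: NaBH4, MeOH/THF, 0 °C
Reagents that add atoms: none
Why: Hydride reduction of an aromatic aldehyde by NaBH4 is chemoselective and leaves the benzyl ethers intact.

Step 3
Reactants: 5 [2,4-bis(benzyloxy)phenyl]methanol
Product: 7 diethyl [2,4-bis(benzyloxy)benzyl]phosphonate, via benzylic bromide 6 (not isolated)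
Conditions: PBr3, Et2O, 0 °C; then P(OEt)3, 110 °C
Reagents that add atoms: triethyl phosphite, CCOP(OCC)OCC
Why: Bromination and Michaelis–Arbuzov reaction in one flask give the phosphonate without storing the labile 2,4-dialkoxybenzyl bromide.

Step 4
Reactants: 8 3,5-dihydroxybenzyl alcohol
Product: 9 [3,5-bis(methoxymethoxy)phenyl]methanol
Conditions: MOMCl (2.2 equiv), K2CO3, acetone, 0 °C → rt
Reagents that add atoms: chloromethyl methyl ether, COCCl
Why: Williamson-type O-alkylation in which K2CO3 deprotonates only the two phenols, so the primary alcohol stays free.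

Step 5
Reactants: 9 [3,5-bis(methoxymethoxy)phenyl]methanol
Product: 10 [2,6-dibromo-3,5-bis(methoxymethoxy)phenyl]methanol
Conditions: NBS (2.05 equiv), MeCN, 0 °C → rt
Reagents that add atoms: N-bromosuccinimide, O=C1CCC(=O)N1Br
Why: Electrophilic aromatic bromination goes twice to the positions para to one OMOM and ortho to the other (C2 and C6), the site between the two OMOM groups being the more hindered.

Step 6
Reactants: 10 [2,6-dibromo-3,5-bis(methoxymethoxy)phenyl]methanol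
Product: 11 tert-butyl{[2,6-dibromo-3,5-bis(methoxymethoxy)benzyl]oxy}diphenylsilane
Conditions: TBDPSCl, imidazole, DMF, rt
Reagents that add atoms: tert-butyl(chloro)diphenylsilane, CC(C)(C)[Si](Cl)(c1ccccc1)c1ccccc1
Why: Silylation of the primary alcohol gives an acid- and base-stable ether whose hindered, weakly basic oxygen has no C–H on the silicon side for a later carbene to attack.

Step 7
Reactants: 11 tert-butyl{[2,6-dibromo-3,5-bis(methoxymethoxy)benzyl]oxy}diphenylsilane; 3 3,5-bis(benzyloxy)-N-methoxy-N-methylbenzamide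
Product: 13 [3,5-bis(benzyloxy)phenyl]{3-bromo-2-[(tert-butyldiphenylsilyloxy)methyl]-4,6-bis(methoxymethoxy)phenyl}methanone, via aryllithium 12 (not isolated)
Conditions: n-BuLi (1.0 equiv), THF, −78 °C, 15 min; then 3, −78 → −40 °C; aq. NH4Cl
Reagents that add atoms: none
Why: Bromine–lithium exchange on one of two equivalent bromines breaks the symmetry and the aryllithium is acylated through the stable Weinreb chelate (Weinreb ketone synthesis), so no over-addition and no carbinol stereocentre arise, while the low temperature prevents silyl migration and the second bromine is kept as the handle for the second dihydrofuran.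

Step 8
Reactants: 13 [3,5-bis(benzyloxy)phenyl]{3-bromo-2-[(tert-butyldiphenylsilyloxy)methyl]-4,6-bis(methoxymethoxy)phenyl}methanone
Product: 14 [3,5-bis(benzyloxy)phenyl]{3-bromo-2-[(tert-butyldiphenylsilyloxy)methyl]-4,6-dihydroxyphenyl}methanone
Conditions: conc. HCl (cat.), MeOH/THF, 30 °C
Reagents that add atoms: none
Why: Acid-catalysed transacetalisation to dimethoxymethane frees both phenols while the TBDPS and benzyl ethers survive.

Step 9
Reactants: 14 [3,5-bis(benzyloxy)phenyl]{3-bromo-2-[(tert-butyldiphenylsilyloxy)methyl]-4,6-dihydroxyphenyl}methanone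
Product: 15 {4-(allyloxy)-3-bromo-2-[(tert-butyldiphenylsilyloxy)methyl]-6-hydroxyphenyl}[3,5-bis(benzyloxy)phenyl]methanone
Conditions: allyl bromide (1.05 equiv), K2CO3 (1.1 equiv), acetone, rt
Reagents that add atoms: allyl bromide, C=CCBr
Why: Williamson etherification takes place selectively at the more acidic, non-chelated hydroxyl para to the ketone, because the ortho hydroxyl is locked in a hydrogen bond to the carbonyl.

Step 10
Reactants: 15 {4-(allyloxy)-3-bromo-2-[(tert-butyldiphenylsilyloxy)methyl]-6-hydroxyphenyl}[3,5-bis(benzyloxy)phenyl]methanone; 16 4-(benzyloxy)benzyl bromide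
Product: 17 {4-(allyloxy)-6-{[4-(benzyloxy)benzyl]oxy}-3-bromo-2-[(tert-butyldiphenylsilyloxy)methyl]phenyl}[3,5-bis(benzyloxy)phenyl]methanone
Conditions: K2CO3, DMF, 60 °C
Reagents that add atoms: none
Why: Williamson etherification under more forcing conditions alkylates the remaining chelated phenol and installs the ArO–CH2–Ar unit whose C–H bond the carbene will enter.

Step 11
Reactants: 17 {4-(allyloxy)-6-{[4-(benzyloxy)benzyl]oxy}-3-bromo-2-[(tert-butyldiphenylsilyloxy)methyl]phenyl}[3,5-bis(benzyloxy)phenyl]methanone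
Product: 18 hydrazone of ketone 17
Conditions: N2H4·H2O (20 equiv), AcOH (cat.), n-BuOH, 110 °C, argon
Reagents that add atoms: hydrazine monohydrate, NN.O
Why: Acid-catalysed condensation with a large excess of hydrazine gives the free hydrazone, forcing conditions being needed because the carbonyl is flanked by two ortho substituents.

Step 12
Reactants: 18 hydrazone of ketone 17
Product: 20 (2S,3R)-6-(allyloxy)-2-[4-(benzyloxy)phenyl]-3-[3,5-bis(benzyloxy)phenyl]-5-bromo-4-[(tert-butyldiphenylsilyloxy)methyl]-2,3-dihydro-1-benzofuran (cis), via diazo compound 19 (not isolated)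
Conditions: MnO2 (8 equiv), CH2Cl2, 0 °C; filter; Rh2(PTAD)4 (1 mol%, enantiomer chosen for (2S,3R)-20), CH2Cl2, −20 → 0 °C
Reagents that add atoms: none
Why: MnO2 dehydrogenates the hydrazone to the diaryldiazomethane and the chiral dirhodium carboxylate converts it into a donor/donor carbene that undergoes enantioselective intramolecular 1,5-C–H insertion into the ArO–CH2–Ar bond, the catalyst fixing C3 as R and the concerted insertion giving the cis C2 epimer (2S).

Step 13
Reactants: 20 (2S,3R)-cis-dihydrobenzofuran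
Product: 21 (2R,3R)-6-(allyloxy)-2-[4-(benzyloxy)phenyl]-3-[3,5-bis(benzyloxy)phenyl]-5-bromo-4-[(tert-butyldiphenylsilyloxy)methyl]-2,3-dihydro-1-benzofuran (trans)
Conditions: TFA (3 equiv), CH2Cl2, 0 °C
Reagents that add atoms: none
Why: Protonation ionises only the C2–O bond (p-alkoxybenzyl cation) and reclosure under thermodynamic control gives the trans-2,3-diaryl isomer (2R) without touching C3.

Step 14
Reactants: 21 (2R,3R)-trans-dihydrobenzofuran silyl ether
Product: 22 [(2R,3R)-6-(allyloxy)-2-[4-(benzyloxy)phenyl]-3-[3,5-bis(benzyloxy)phenyl]-5-bromo-2,3-dihydro-1-benzofuran-4-yl]methanol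
Conditions: TBAF, THF, 0 °C → rt
Reagents that add atoms: none
Why: Fluoride-mediated desilylation frees the primary benzylic alcohol, nothing else in 21 being fluoride-labile.

Step 15
Reactants: 22 [(2R,3R)-6-(allyloxy)-2-[4-(benzyloxy)phenyl]-3-[3,5-bis(benzyloxy)phenyl]-5-bromo-2,3-dihydro-1-benzofuran-4-yl]methanol
Product: 23 (2R,3R)-6-(allyloxy)-2-[4-(benzyloxy)phenyl]-3-[3,5-bis(benzyloxy)phenyl]-5-bromo-2,3-dihydro-1-benzofuran-4-carbaldehyde
Conditions: laccase (Trametes versicolor), TEMPO (20 mol%), O2 (1 atm), NaOAc buffer pH 4.5/toluene, 30 °C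
Reagents that add atoms: none
Why: Laccase–TEMPO aerobic oxidation, in which the laccase (an oxidoreductase of the multicopper oxidase class) uses O2 to regenerate the oxoammonium form of TEMPO, takes the primary benzylic alcohol to the aldehyde without over-oxidation and without touching the allyl ether, the aryl bromide or the benzyl ethers.

Step 16
Reactants: 23 (2R,3R)-dihydrobenzofuran-4-carbaldehyde; 7 diethyl [2,4-bis(benzyloxy)benzyl]phosphonate
Product: 24 (2R,3R)-6-(allyloxy)-2-[4-(benzyloxy)phenyl]-3-[3,5-bis(benzyloxy)phenyl]-4-{(E)-2-[2,4-bis(benzyloxy)phenyl]ethenyl}-5-bromo-2,3-dihydro-1-benzofuran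
Conditions: KOtBu, THF, 0 °C → rt
Reagents that add atoms: none
Why: Horner–Wadsworth–Emmons olefination of the non-enolisable aldehyde with the stabilised benzylic phosphonate anion gives the (E)-stilbene.

Step 17
Reactants: 24 (2R,3R)-(E)-stilbene
Product: 25 (7R,8R,7′R)-tetracyclic bromo allyl ether (seven-membered ring closed between ring B and C7′)
Conditions: TFA (10 equiv), CH2Cl2 (5 mM), −20 → 0 °C
Reagents that add atoms: none
Why: Protonation of the stilbene at C8′ gives the C7′ cation stabilised by the ortho/para-benzyloxy groups of ring C, and intramolecular Friedel–Crafts alkylation by the ortho carbon of ring B (the only arene in reach) closes the seven-membered ring, the C8 stereocentre steering ring C to the less hindered face so that C7′ forms as R.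

Step 18
Reactants: 25 (7R,8R,7′R)-tetracyclic bromo allyl ether
Product: 26 (7R,8R,7′R)-tetracyclic bromophenol
Conditions: Pd(PPh3)4 (5 mol%), morpholine, THF, rt
Reagents that add atoms: none
Why: Tsuji–Trost deallylation through a π-allyl palladium complex trapped by morpholine frees the phenol at room temperature, where the hindered electron-rich aryl bromide does not react.

Step 19
Reactants: 26 (7R,8R,7′R)-tetracyclic bromophenol; 5 [2,4-bis(benzyloxy)phenyl]methanol
Product: 27 (7R,8R,7′R)-tetracyclic aryl bromide carrying the 2,4-bis(benzyloxy)benzyl ether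
Conditions: PPh3, DIAD, THF, 0 °C → rt
Reagents that add atoms: none
Why: Mitsunobu etherification of the acidic ortho-bromophenol with the primary benzylic alcohol installs the acid-labile benzyl ether that carries ring E only now, after the acid steps it would not have survived.

Step 20
Reactants: 27 (7R,8R,7′R)-tetracyclic aryl bromide; 3 3,5-bis(benzyloxy)-N-methoxy-N-methylbenzamide
Product: 29 (7R,8R,7′R)-tetracyclic diaryl ketone [3,5-bis(benzyloxy)benzoyl in place of Br], via aryllithium 28 (not isolated)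
Conditions: n-BuLi (1.05 equiv), THF, −78 °C, 10 min; then 3 (2 equiv), −78 → −30 °C; aq. NH4Cl
Reagents that add atoms: none
Why: Bromine–lithium exchange, which at −78 °C outruns deprotonation of the benzylic positions, followed by Weinreb ketone synthesis as in step 7.

Step 21
Reactants: 29 (7R,8R,7′R)-tetracyclic diaryl ketone
Product: 30 hydrazone of ketone 29
Conditions: N2H4·H2O (20 equiv), AcOH (cat.), n-BuOH, 110 °C, argon
Reagents that add atoms: hydrazine monohydrate, NN.O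
Why: Acid-catalysed hydrazone condensation as in step 11, the excess hydrazine keeping the medium too weakly acidic to cleave the dialkoxybenzyl ether.

Step 22
Reactants: 30 hydrazone of ketone 29
Product: 32 (7R,8R,7′R,7″R,8″S)-nona-O-benzyl ether carrying the cis second dihydrofuran, via diazo compound 31 (not isolated)
Conditions: MnO2 (8 equiv), CH2Cl2, 0 °C; filter; Rh2(PTAD)4 (2 mol%, enantiomer chosen for the required 8″S configuration), CH2Cl2, −20 → 0 °C
Reagents that add atoms: none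
Why: Diazo formation and enantioselective donor/donor carbene 1,5-C–H insertion as in step 12, the catalyst now setting C8″ as S and the concerted insertion giving the cis C7″ epimer (7″R).

Step 23
Reactants: 32 (7R,8R,7′R,7″R,8″S)-nona-O-benzyl ether
Product: 33 (7R,8R,7′R,7″S,8″S)-nona-O-benzyl ether of the target
Conditions: TFA (2 equiv), CH2Cl2, −20 → 0 °C
Reagents that add atoms: none
Why: Acid-mediated ionisation and reclosure of the C7″–O bond, very easy because ring E is an ortho/para-dibenzyloxyphenyl group, gives the trans dihydrofuran (7″S) while C8″ and the other stereocentres are untouched.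

Step 24
Reactants: 33 (7R,8R,7′R,7″S,8″S)-nona-O-benzyl ether of the target
Product: 34 CNP0283541.1
Conditions: H2 (1 atm), 10% Pd/C, EtOAc/MeOH 1:1, rt
Reagents that add atoms: none
Why: Heterogeneous hydrogenolysis cleaves the nine primary O-benzyl ethers much faster than the hindered cyclic benzylic C–O bonds of the two dihydrofurans and gives the nonaphenol.

**Compound list**

1 | 3,5-bis(benzyloxy)benzoic acid | OC(=O)c1cc(OCc2ccccc2)cc(OCc2ccccc2)c1 | starting material
2 | 3,5-bis(benzyloxy)benzoyl chloride | ClC(=O)c1cc(OCc2ccccc2)cc(OCc2ccccc2)c1 | intermediate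
3 | 3,5-bis(benzyloxy)-N-methoxy-N-methylbenzamide | CON(C)C(=O)c1cc(OCc2ccccc2)cc(OCc2ccccc2)c1 | intermediate
4 | 2,4-bis(benzyloxy)benzaldehyde | O=Cc1ccc(OCc2ccccc2)cc1OCc1ccccc1 | starting material
5 | [2,4-bis(benzyloxy)phenyl]methanol | OCc1ccc(OCc2ccccc2)cc1OCc1ccccc1 | intermediate
6 | 2,4-bis(benzyloxy)benzyl bromide | BrCc1ccc(OCc2ccccc2)cc1OCc1ccccc1 | intermediate
7 | diethyl [2,4-bis(benzyloxy)benzyl]phosphonate | CCOP(=O)(Cc1ccc(OCc2ccccc2)cc1OCc1ccccc1)OCC | intermediate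
8 | 3,5-dihydroxybenzyl alcohol | OCc1cc(O)cc(O)c1 | starting material
9 | [3,5-bis(methoxymethoxy)phenyl]methanol | OCc1cc(OCOC)cc(OCOC)c1 | intermediate
10 | [2,6-dibromo-3,5-bis(methoxymethoxy)phenyl]methanol | OCc1c(Br)c(OCOC)cc(OCOC)c1Br | intermediate
11 | tert-butyl{[2,6-dibromo-3,5-bis(methoxymethoxy)benzyl]oxy}diphenylsilane | CC(C)(C)[Si](OCc1c(Br)c(OCOC)cc(OCOC)c1Br)(c1ccccc1)c1ccccc1 | intermediate
12 | {3-bromo-2-[(tert-butyldiphenylsilyloxy)methyl]-4,6-bis(methoxymethoxy)phenyl}lithium | [Li]c1c(OCOC)cc(OCOC)c(Br)c1CO[Si](C(C)(C)C)(c1ccccc1)c1ccccc1 | intermediate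
13 | [3,5-bis(benzyloxy)phenyl]{3-bromo-2-[(tert-butyldiphenylsilyloxy)methyl]-4,6-bis(methoxymethoxy)phenyl}methanone | O=C(c1cc(OCc2ccccc2)cc(OCc2ccccc2)c1)c1c(OCOC)cc(OCOC)c(Br)c1CO[Si](C(C)(C)C)(c1ccccc1)c1ccccc1 | intermediate
14 | [3,5-bis(benzyloxy)phenyl]{3-bromo-2-[(tert-butyldiphenylsilyloxy)methyl]-4,6-dihydroxyphenyl}methanone | O=C(c1cc(OCc2ccccc2)cc(OCc2ccccc2)c1)c1c(O)cc(O)c(Br)c1CO[Si](C(C)(C)C)(c1ccccc1)c1ccccc1 | intermediate
15 | {4-(allyloxy)-3-bromo-2-[(tert-butyldiphenylsilyloxy)methyl]-6-hydroxyphenyl}[3,5-bis(benzyloxy)phenyl]methanone | O=C(c1cc(OCc2ccccc2)cc(OCc2ccccc2)c1)c1c(O)cc(OCC=C)c(Br)c1CO[Si](C(C)(C)C)(c1ccccc1)c1ccccc1 | intermediate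
16 | 4-(benzyloxy)benzyl bromide | BrCc1ccc(OCc2ccccc2)cc1 | starting material
17 | {4-(allyloxy)-6-{[4-(benzyloxy)benzyl]oxy}-3-bromo-2-[(tert-butyldiphenylsilyloxy)methyl]phenyl}[3,5-bis(benzyloxy)phenyl]methanone | O=C(c1cc(OCc2ccccc2)cc(OCc2ccccc2)c1)c1c(OCc2ccc(OCc3ccccc3)cc2)cc(OCC=C)c(Br)c1CO[Si](C(C)(C)C)(c1ccccc1)c1ccccc1 | intermediate
18 | hydrazone of ketone 17 (C=N–NH2 in place of C=O) | NN=C(c1cc(OCc2ccccc2)cc(OCc2ccccc2)c1)c1c(OCc2ccc(OCc3ccccc3)cc2)cc(OCC=C)c(Br)c1CO[Si](C(C)(C)C)(c1ccccc1)c1ccccc1 | intermediate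
19 | diaryldiazomethane from 18 (C=N2 in place of C=O of 17) | [N-]=[N+]=C(c1cc(OCc2ccccc2)cc(OCc2ccccc2)c1)c1c(OCc2ccc(OCc3ccccc3)cc2)cc(OCC=C)c(Br)c1CO[Si](C(C)(C)C)(c1ccccc1)c1ccccc1 | intermediate
20 | (2S,3R)-6-(allyloxy)-2-[4-(benzyloxy)phenyl]-3-[3,5-bis(benzyloxy)phenyl]-5-bromo-4-[(tert-butyldiphenylsilyloxy)methyl]-2,3-dihydro-1-benzofuran (cis) | O(Cc1ccccc1)c1ccc([C@H]2Oc3cc(OCC=C)c(Br)c(CO[Si](C(C)(C)C)(c4ccccc4)c4ccccc4)c3[C@H]2c2cc(OCc3ccccc3)cc(OCc3ccccc3)c2)cc1 | intermediate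
21 | (2R,3R)-6-(allyloxy)-2-[4-(benzyloxy)phenyl]-3-[3,5-bis(benzyloxy)phenyl]-5-bromo-4-[(tert-butyldiphenylsilyloxy)methyl]-2,3-dihydro-1-benzofuran (trans) | O(Cc1ccccc1)c1ccc([C@@H]2Oc3cc(OCC=C)c(Br)c(CO[Si](C(C)(C)C)(c4ccccc4)c4ccccc4)c3[C@H]2c2cc(OCc3ccccc3)cc(OCc3ccccc3)c2)cc1 | intermediate
22 | [(2R,3R)-6-(allyloxy)-2-[4-(benzyloxy)phenyl]-3-[3,5-bis(benzyloxy)phenyl]-5-bromo-2,3-dihydro-1-benzofuran-4-yl]methanol | O(Cc1ccccc1)c1ccc([C@@H]2Oc3cc(OCC=C)c(Br)c(CO)c3[C@H]2c2cc(OCc3ccccc3)cc(OCc3ccccc3)c2)cc1 | intermediate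
23 | (2R,3R)-6-(allyloxy)-2-[4-(benzyloxy)phenyl]-3-[3,5-bis(benzyloxy)phenyl]-5-bromo-2,3-dihydro-1-benzofuran-4-carbaldehyde | O(Cc1ccccc1)c1ccc([C@@H]2Oc3cc(OCC=C)c(Br)c(C=O)c3[C@H]2c2cc(OCc3ccccc3)cc(OCc3ccccc3)c2)cc1 | intermediate
24 | (2R,3R)-6-(allyloxy)-2-[4-(benzyloxy)phenyl]-3-[3,5-bis(benzyloxy)phenyl]-4-{(E)-2-[2,4-bis(benzyloxy)phenyl]ethenyl}-5-bromo-2,3-dihydro-1-benzofuran | O(Cc1ccccc1)c1ccc([C@@H]2Oc3cc(OCC=C)c(Br)c(/C=C/c4ccc(OCc5ccccc5)cc4OCc4ccccc4)c3[C@H]2c2cc(OCc3ccccc3)cc(OCc3ccccc3)c2)cc1 | intermediate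
25 | (7R,8R,7′R)-tetracyclic bromo allyl ether: trans-dihydrofuran of 24 in which the ortho carbon of ring B is bonded to C7′H(ring C), C7′ being linked through C8′H2 to ring D; ring D keeps Br and O-allyl | O(Cc1ccccc1)c1ccc([C@@H]2Oc3cc(OCC=C)c(Br)c5c3[C@H]2c2cc(OCc3ccccc3)cc(OCc3ccccc3)c2[C@@H](c2ccc(OCc3ccccc3)cc2OCc2ccccc2)C5)cc1 | intermediate
26 | (7R,8R,7′R)-tetracyclic bromophenol: 25 with OH in place of O-allyl | O(Cc1ccccc1)c1ccc([C@@H]2Oc3cc(O)c(Br)c5c3[C@H]2c2cc(OCc3ccccc3)cc(OCc3ccccc3)c2[C@@H](c2ccc(OCc3ccccc3)cc2OCc2ccccc2)C5)cc1 | intermediate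
27 | (7R,8R,7′R)-tetracyclic aryl bromide: 26 with the phenol as its 2,4-bis(benzyloxy)benzyl ether | O(Cc1ccccc1)c1ccc([C@@H]2Oc3cc(OCc4ccc(OCc6ccccc6)cc4OCc4ccccc4)c(Br)c5c3[C@H]2c2cc(OCc3ccccc3)cc(OCc3ccccc3)c2[C@@H](c2ccc(OCc3ccccc3)cc2OCc2ccccc2)C5)cc1 | intermediate
28 | aryllithium: 27 with Li in place of Br | O(Cc1ccccc1)c1ccc([C@@H]2Oc3cc(OCc4ccc(OCc6ccccc6)cc4OCc4ccccc4)c([Li])c5c3[C@H]2c2cc(OCc3ccccc3)cc(OCc3ccccc3)c2[C@@H](c2ccc(OCc3ccccc3)cc2OCc2ccccc2)C5)cc1 | intermediate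
29 | (7R,8R,7′R)-tetracyclic diaryl ketone: 27 with 3,5-bis(benzyloxy)benzoyl in place of Br | O(Cc1ccccc1)c1ccc([C@@H]2Oc3cc(OCc4ccc(OCc6ccccc6)cc4OCc4ccccc4)c(C(=O)c4cc(OCc6ccccc6)cc(OCc6ccccc6)c4)c5c3[C@H]2c2cc(OCc3ccccc3)cc(OCc3ccccc3)c2[C@@H](c2ccc(OCc3ccccc3)cc2OCc2ccccc2)C5)cc1 | intermediate
30 | hydrazone of ketone 29 | O(Cc1ccccc1)c1ccc([C@@H]2Oc3cc(OCc4ccc(OCc6ccccc6)cc4OCc4ccccc4)c(C(=NN)c4cc(OCc6ccccc6)cc(OCc6ccccc6)c4)c5c3[C@H]2c2cc(OCc3ccccc3)cc(OCc3ccccc3)c2[C@@H](c2ccc(OCc3ccccc3)cc2OCc2ccccc2)C5)cc1 | intermediate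
31 | diaryldiazomethane from 30 | O(Cc1ccccc1)c1ccc([C@@H]2Oc3cc(OCc4ccc(OCc6ccccc6)cc4OCc4ccccc4)c(C(=[N+]=[N-])c4cc(OCc6ccccc6)cc(OCc6ccccc6)c4)c5c3[C@H]2c2cc(OCc3ccccc3)cc(OCc3ccccc3)c2[C@@H](c2ccc(OCc3ccccc3)cc2OCc2ccccc2)C5)cc1 | intermediate
32 | (7R,8R,7′R,7″R,8″S)-nona-O-benzyl ether carrying the cis second dihydrofuran [C7″ bears 2,4-bis(benzyloxy)phenyl, C8″ bears 3,5-bis(benzyloxy)phenyl] | O(Cc1ccccc1)c1ccc([C@@H]2Oc3cc4c(c5c3[C@H]2c2cc(OCc3ccccc3)cc(OCc3ccccc3)c2[C@@H](c2ccc(OCc3ccccc3)cc2OCc2ccccc2)C5)[C@H](c2cc(OCc3ccccc3)cc(OCc3ccccc3)c2)[C@H](c2ccc(OCc3ccccc3)cc2OCc2ccccc2)O4)cc1 | intermediate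
33 | (7R,8R,7′R,7″S,8″S)-nona-O-benzyl ether of the target (both dihydrofurans trans) | O(Cc1ccccc1)c1ccc([C@@H]2Oc3cc4c(c5c3[C@H]2c2cc(OCc3ccccc3)cc(OCc3ccccc3)c2[C@@H](c2ccc(OCc3ccccc3)cc2OCc2ccccc2)C5)[C@H](c2cc(OCc3ccccc3)cc(OCc3ccccc3)c2)[C@@H](c2ccc(OCc3ccccc3)cc2OCc2ccccc2)O4)cc1 | intermediate
34 | CNP0283541.1, (7R,8R,7′R,7″S,8″S)-nonaphenol | Oc1ccc([C@@H]2Oc3cc4c(c5c3[C@H]2c2cc(O)cc(O)c2[C@@H](c2ccc(O)cc2O)C5)[C@H](c2cc(O)cc(O)c2)[C@@H](c2ccc(O)cc2O)O4)cc1 | target

**Step count and risks**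

Total steps: 24. Longest linear sequence: 21 steps (steps 4 to 24, from 3,5-dihydroxybenzyl alcohol 8).

Steps most likely to fail:

Step 11 (hydrazone on a ketone flanked by two ortho substituents; the same concern applies to step 21). If hydrazine does not condense with 17, the two operations are exchanged. The fallback sets out from 15, whose carbonyl is held in plane and activated by the hydrogen bond of the free ortho-hydroxyl, and condensation with N2H4·H2O (EtOH, 80 °C) gives the ortho-hydroxyaryl ketone hydrazone F1. O-Alkylation of its phenoxide by bromide 16 (Cs2CO3, DMF, 0 °C → rt; the neutral hydrazone NH2 is far less nucleophilic than the phenoxide) comes back to the route at 18.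

Step 17 (cationic seven-membered ring closure; the risks are acid opening of the dihydrofuran followed by indane formation and a low diastereomer ratio at C7′). The cation is then made from a carbinol under a mild Lewis acid at −78 °C instead of from the stilbene in TFA. The fallback sets out from alcohol 22, and SOCl2/Et3N (CH2Cl2, 0 °C) gives the benzylic chloride F2. Zinc insertion (Zn dust, LiCl, THF, rt) gives the benzylic zinc chloride F3. MgCl2-promoted addition of this zinc reagent to aldehyde 4 gives the 1-aryl-2-arylethanol F4 as both carbinol epimers, which ionise to the same cation. BF3·OEt2 (CH2Cl2, −78 °C) then effects the same Friedel–Crafts closure and comes back to the route at 25.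

Step 20 (acylation of a very hindered aryllithium next to a benzylic ether late in the route). If 28 does not add cleanly to Weinreb amide 3, it is trapped at −78 °C by the far more electrophilic, commercial 3,5-bis(benzyloxy)benzaldehyde (O=Cc1cc(OCc2ccccc2)cc(OCc2ccccc2)c1). The fallback sets out from bromide 27 and gives the diarylmethanol F5 as both carbinol epimers, which is of no consequence. Oxidation by Dess–Martin periodinane (NaHCO3, CH2Cl2, rt) comes back to the route at 29.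

**Further compounds**

F1 | step 11 | {4-(allyloxy)-3-bromo-2-[(tert-butyldiphenylsilyloxy)methyl]-6-hydroxyphenyl}[3,5-bis(benzyloxy)phenyl]methanone hydrazone | NN=C(c1cc(OCc2ccccc2)cc(OCc2ccccc2)c1)c1c(O)cc(OCC=C)c(Br)c1CO[Si](C(C)(C)C)(c1ccccc1)c1ccccc1
F2 | step 17 | (2R,3R)-6-(allyloxy)-2-[4-(benzyloxy)phenyl]-3-[3,5-bis(benzyloxy)phenyl]-5-bromo-4-(chloromethyl)-2,3-dihydro-1-benzofuran | O(Cc1ccccc1)c1ccc([C@@H]2Oc3cc(OCC=C)c(Br)c(CCl)c3[C@H]2c2cc(OCc3ccccc3)cc(OCc3ccccc3)c2)cc1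
F3 | step 17 | benzylic zinc chloride from F2 (CH2ZnCl in place of CH2Cl) | O(Cc1ccccc1)c1ccc([C@@H]2Oc3cc(OCC=C)c(Br)c(C[Zn]Cl)c3[C@H]2c2cc(OCc3ccccc3)cc(OCc3ccccc3)c2)cc1
F4 | step 17 | 2-[(2R,3R)-6-(allyloxy)-2-[4-(benzyloxy)phenyl]-3-[3,5-bis(benzyloxy)phenyl]-5-bromo-2,3-dihydro-1-benzofuran-4-yl]-1-[2,4-bis(benzyloxy)phenyl]ethanol (both carbinol epimers) | O(Cc1ccccc1)c1ccc([C@@H]2Oc3cc(OCC=C)c(Br)c(CC(O)c4ccc(OCc5ccccc5)cc4OCc4ccccc4)c3[C@H]2c2cc(OCc3ccccc3)cc(OCc3ccccc3)c2)cc1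
F5 | step 20 | (7R,8R,7′R)-diarylmethanol: 27 with [3,5-bis(benzyloxy)phenyl](hydroxy)methyl in place of Br (both carbinol epimers) | O(Cc1ccccc1)c1ccc([C@@H]2Oc3cc(OCc4ccc(OCc6ccccc6)cc4OCc4ccccc4)c(C(O)c4cc(OCc6ccccc6)cc(OCc6ccccc6)c4)c5c3[C@H]2c2cc(OCc3ccccc3)cc(OCc3ccccc3)c2[C@@H](c2ccc(OCc3ccccc3)cc2OCc2ccccc2)C5)cc1
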